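**Strategy.** The butenolide (O–C6–C7=C11–C12) is fused to the ten-membered carbocycle through the C6–C7 bond. A hetero-Pauson–Khand [2+2+1] union of an aldehyde (C6), an alkyne (C7≡C11) and CO (C12) therefore closes both rings at once. The precursor is an acyclic (Z)-enal/alkyne in which the C1 ketone and the C8 hydroxyl, 1,4-related in the ring, are tied up as a cyclic methyl ketal (a 2,5-cis oxolane). This temporary ring masks the ketone, protects O8 and folds the chain. C10 comes from (S)-citramalic acid, C8 from an alkynone transfer hydrogenation, C6 from the key step; three acylations finish the synthesis.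

Key step: step 13

Remark: germacranolide numbering is used (C1 ring ketone, C4=C5, C6 lactone carbinol, C7=C11, C8 ester carbinol, C10 quaternary carbinol, C12 lactone carbonyl, C13 CH2O); the sense of the transfer hydrogenation in step 3 is assumed to follow that of simple alkynyl ketones.

Step 1
Reactants: 1 (S)-citramalic acid
Product: 2 2-[(4S)-2,2,4-trimethyl-5-oxo-1,3-dioxolan-4-yl]acetic acid
Conditions: 2,2-dimethoxypropane, pyridinium p-toluenesulfonate (cat.), CH2Cl2, rt
Reagents that add atoms: 2,2-dimethoxypropane, COC(C)(C)OC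
Why: Acid-catalysed ketal exchange (acetonide formation) should engage the α-hydroxy acid selectively as the five-membered dioxolanone, as with malic acid, leaving the C8 carboxyl free and C10 untouched.

Step 2
Reactants: 2 2-[(4S)-2,2,4-trimethyl-5-oxo-1,3-dioxolan-4-yl]acetic acid, 3 tert-butyl(diphenyl)(prop-2-yn-1-yloxy)silane
Product: 5 (5S)-5-{5-[(tert-butyldiphenylsilyl)oxy]-2-oxopent-3-yn-1-yl}-2,2,5-trimethyl-1,3-dioxolan-4-one, via acid chloride 4 (not isolated)
Conditions: (COCl)2, DMF (cat.), CH2Cl2, 0 °C to rt; then 3, PdCl2(PPh3)2 (cat.), CuI (cat.), Et3N, THF, rt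
Reagents that add atoms: none
Why: Acid chloride formation followed by acyl Sonogashira coupling should give the alkynone without touching the dioxolanone, and C10 carries no hydrogen that could epimerise.

Step 3
Reactants: 5 (5S)-5-{5-[(tert-butyldiphenylsilyl)oxy]-2-oxopent-3-yn-1-yl}-2,2,5-trimethyl-1,3-dioxolan-4-one
Product: 6 (5S)-5-{(2S)-5-[(tert-butyldiphenylsilyl)oxy]-2-hydroxypent-3-yn-1-yl}-2,2,5-trimethyl-1,3-dioxolan-4-one
Conditions: RuCl[(S,S)-TsDPEN](p-cymene) (cat.), 2-propanol, rt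
Reagents that add atoms: none
Why: Noyori asymmetric transfer hydrogenation of alkynyl ketones is catalyst-controlled, and the (S,S)-ligand should deliver hydride to give the (S)-carbinol at C8 (alkynyl in the role of aryl), overriding the remote C10 centre.

Step 4
Reactants: 6 (5S)-5-{(2S)-5-[(tert-butyldiphenylsilyl)oxy]-2-hydroxypent-3-yn-1-yl}-2,2,5-trimethyl-1,3-dioxolan-4-one
Product: 7 (3S,5S)-5-{3-[(tert-butyldiphenylsilyl)oxy]prop-1-yn-1-yl}-3-hydroxy-3-methyloxolan-2-one
Conditions: camphorsulfonic acid (cat.), toluene, 40 °C, acetone removed under reduced pressure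
Reagents that add atoms: none
Why: Acid-catalysed translactonisation: the C8 hydroxyl should attack the dioxolanone carbonyl to form the γ-lactone, driven by loss of acetone, with no stereocentre affected.

Step 5
Reactants: 7 (3S,5S)-5-{3-[(tert-butyldiphenylsilyl)oxy]prop-1-yn-1-yl}-3-hydroxy-3-methyloxolan-2-one
Product: 8 (3S,5S)-5-{3-[(tert-butyldiphenylsilyl)oxy]prop-1-yn-1-yl}-3-methyl-3-[(trimethylsilyl)oxy]oxolan-2-one
Conditions: Me3SiOTf, Et3N, CH2Cl2, −78 to 0 °C
Reagents that add atoms: trimethylsilyl trifluoromethanesulfonate, C[Si](C)(C)OS(=O)(=O)C(F)(F)F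
Why: Silyl ether formation with the silyl triflate should cap the tertiary hydroxyl, the only acidic proton, before the organolithium step.

Step 6
Reactants: 9 but-2-yn-1-ol
Product: 10 (2Z)-3-iodobut-2-en-1-ol
Conditions: NaAlH2(OCH2CH2OCH3)2, THF, 0 °C to rt; then I2, −78 °C
Reagents that add atoms: iodine, II
Why: Hydroxyl-directed trans-hydroalumination places aluminium at C3 cis to the CH2O group and iodinolysis with retention should give the (Z)-iodoalkene, which fixes the C4=C5 geometry of the target.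

Step 7
Reactants: 10 (2Z)-3-iodobut-2-en-1-ol
Product: 11 tert-butyl{[(2Z)-3-iodobut-2-en-1-yl]oxy}dimethylsilane
Conditions: t-BuMe2SiCl, imidazole, CH2Cl2, rt
Reagents that add atoms: tert-butyldimethylsilyl chloride, CC(C)(C)[Si](C)(C)Cl
Why: Standard silyl ether formation; this group should resist 1,4-silyl migration at −78 °C in the next step and is cleaved later by acidic methanol.

Step 8
Reactants: 11 tert-butyl{[(2Z)-3-iodobut-2-en-1-yl]oxy}dimethylsilane, 12 oxirane
Product: 14 (3Z)-5-[(tert-butyldimethylsilyl)oxy]-3-methylpent-3-en-1-ol, via alkenyllithium 13 (not isolated)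
Conditions: t-BuLi (2.1 equiv), Et2O, −78 °C; then 12, BF3·OEt2, −78 °C
Reagents that add atoms: none
Why: Iodine–lithium exchange proceeds with retention of alkene geometry and Lewis-acid-promoted epoxide opening should add C2 and C3 at low temperature.

Step 9
Reactants: 14 (3Z)-5-[(tert-butyldimethylsilyl)oxy]-3-methylpent-3-en-1-ol
Product: 15 tert-butyl{[(2Z)-5-iodo-3-methylpent-2-en-1-yl]oxy}dimethylsilane
Conditions: I2, PPh3, imidazole, CH2Cl2, 0 °C
Reagents that add atoms: iodine, II
Why: Appel-type iodination of the primary alcohol under buffered conditions should leave the allylic silyl ether and the alkene intact.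

Step 10
Reactants: 15 tert-butyl{[(2Z)-5-iodo-3-methylpent-2-en-1-yl]oxy}dimethylsilane, 8 (3S,5S)-5-{3-[(tert-butyldiphenylsilyl)oxy]prop-1-yn-1-yl}-3-methyl-3-[(trimethylsilyl)oxy]oxolan-2-one
Product: 17 (3S,5S)-2-{(3Z)-5-[(tert-butyldimethylsilyl)oxy]-3-methylpent-3-en-1-yl}-5-{3-[(tert-butyldiphenylsilyl)oxy]prop-1-yn-1-yl}-3-methyl-3-[(trimethylsilyl)oxy]oxolan-2-ol (lactol, both C2 epimers), via alkyllithium 16 (not isolated)
Conditions: t-BuLi (2.05 equiv), Et2O–pentane, −78 °C; then 8 in THF, −78 °C; aq NH4Cl at −78 °C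
Reagents that add atoms: none
Why: Iodine–lithium exchange and 1,2-addition to the lactone should stop at the hemiketal, because the lactone has no α-hydrogen and the tetrahedral lithium alkoxide is stable at −78 °C, as in additions of organolithiums to silylated sugar lactones.

Step 11
Reactants: 17 lactol (both C2 epimers)
Product: 18 (2Z)-5-[(2S,3S,5S)-5-{3-[(tert-butyldiphenylsilyl)oxy]prop-1-yn-1-yl}-3-hydroxy-2-methoxy-3-methyloxolan-2-yl]-3-methylpent-2-en-1-ol
Conditions: camphorsulfonic acid (cat.), MeOH, 0 °C; chromatographic separation, the (2R) epimer being resubmitted to the same conditions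
Reagents that add atoms: methanol, CO
Why: Acid-catalysed ketalisation through the cyclic oxocarbenium ion should give the methyl ketal while acidic methanol cleaves the primary allylic and the trimethylsilyl ethers and spares the diphenylsilyl ether; the ketal carbon forms as two equilibrating epimers, of which the (2S) one, with the pentenyl chain cis to the alkynyl group, is collected.

Step 12
Reactants: 18 (2Z)-5-[(2S,3S,5S)-5-{3-[(tert-butyldiphenylsilyl)oxy]prop-1-yn-1-yl}-3-hydroxy-2-methoxy-3-methyloxolan-2-yl]-3-methylpent-2-en-1-ol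
Product: 19 (2Z)-5-[(2S,3S,5S)-5-{3-[(tert-butyldiphenylsilyl)oxy]prop-1-yn-1-yl}-3-hydroxy-2-methoxy-3-methyloxolan-2-yl]-3-methylpent-2-enal
Conditions: MnO2 (excess), CH2Cl2, rt
Reagents that add atoms: none
Why: MnO2 allylic oxidation should convert only the primary allylic alcohol and keep the Z geometry (as for nerol to neral), the tertiary alcohol being inert.

Step 13
Reactants: 19 (2Z)-5-[(2S,3S,5S)-5-{3-[(tert-butyldiphenylsilyl)oxy]prop-1-yn-1-yl}-3-hydroxy-2-methoxy-3-methyloxolan-2-yl]-3-methylpent-2-enal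
Product: 20 (1S,4Z,6R,8S,10S)-13-[(tert-butyldiphenylsilyl)oxy]-10-hydroxy-1-methoxy-1,8-epoxygermacra-4,7(11)-dien-12,6-olide
Conditions: Mo(CO)6 (1.2 equiv), DMSO (10 equiv), toluene, 100 °C, slow addition of 19 to a final 0.002 M
Reagents that add atoms: carbon monoxide delivered by Mo(CO)6, [C-]#[O+]
Why: Proposed new method: DMSO strips CO from Mo(CO)6 to give a zerovalent molybdenum carbonyl fragment that binds the alkyne C7≡C11 and the aldehyde C6=O; oxidative cyclisation forms C6–C7 in an oxamolybdacyclopentene, CO inserts into the Mo–C11 bond (C11–C12) and C–O reductive elimination releases the butenolide, a hetero-Pauson–Khand [2+2+1] cycloaddition. The closest known reaction type is the Mo(CO)6/DMSO hetero-Pauson–Khand reaction of 1,6- and 1,7-alkynals to fused butenolides; the new element is the ring size, for which the nearest analogy is the oxidative cyclisation that underlies nickel-mediated macrocyclisation of alkynals. The butenolide closes in the [2+2+1] mode and the ten-membered carbocycle closes at the same C6–C7 bond in the exo sense (C11 stays outside the ring), the two ends being held together by the cis-2,5-disubstituted oxolane and the 4Z alkene. C6 is controlled by the C8 stereocentre: the nine-membered oxa-bridged ring (O–C1–C2–C3–C4=C5–C6–C7–C8) should leave the planar C6–C7–C8 unit on one face, so C5 is expected on the face of the butenolide plane that carries the C8–O bond (C8–H lying in that plane to avoid allylic strain with C13), which corresponds to 6R. Regioselectivity is secured by the tether, since bonding of C6 to C11 would place an E-configured tetrasubstituted alkene in an eleven-membered ring. Chemoselectivity is secured by the ketal, which removes the C1 ketone that would otherwise undergo 1,6-alkynone cyclisation, and by the trisubstituted alkene, which is too hindered for a carbocyclic Pauson–Khand reaction.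

Step 14
Reactants: 20 (1S,4Z,6R,8S,10S)-13-[(tert-butyldiphenylsilyl)oxy]-10-hydroxy-1-methoxy-1,8-epoxygermacra-4,7(11)-dien-12,6-olide
Product: 22 (4Z,6R,8S,10S)-8,10,13-trihydroxy-1-oxogermacra-4,7(11)-dien-12,6-olide (in equilibrium with its 1,8-hemiketal), via ketal diol 21 (not isolated)
Conditions: n-Bu4NF, AcOH, THF, 0 °C to rt; then 1 M aq HCl, rt
Reagents that add atoms: water, O
Why: Buffered fluoride desilylation should spare the base-sensitive butenolide, and dilute acid then hydrolyses the bicyclic ketal to the C1 ketone and the free C8 hydroxyl without disturbing C6, C8 or C10.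

Step 15
Reactants: 22 (4Z,6R,8S,10S)-8,10,13-trihydroxy-1-oxogermacra-4,7(11)-dien-12,6-olide
Product: 23 (4Z,6R,8S,10S)-13-acetoxy-8,10-dihydroxy-1-oxogermacra-4,7(11)-dien-12,6-olide
Conditions: AcCl (1.05 equiv), 2,4,6-collidine, CH2Cl2, −78 °C
Reagents that add atoms: acetyl chloride, CC(=O)Cl
Why: Selective acylation: at low temperature acetyl chloride with a hindered base should acylate the unhindered primary allylic alcohol in preference to the secondary (partly hemiketal-masked) and tertiary hydroxyls.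

Step 16
Reactants: 23 (4Z,6R,8S,10S)-13-acetoxy-8,10-dihydroxy-1-oxogermacra-4,7(11)-dien-12,6-olide
Product: 24 (4Z,6R,8S,10S)-13-acetoxy-10-hydroxy-8-(methacryloyloxy)-1-oxogermacra-4,7(11)-dien-12,6-olide
Conditions: methacrylic anhydride, DMAP (cat.), Et3N, CH2Cl2, 0 °C to rt
Reagents that add atoms: methacrylic anhydride, C=C(C)C(=O)OC(=O)C(C)=C
Why: DMAP-catalysed acylation should esterify the secondary C8 hydroxyl, drawn from the hydroxy ketone–hemiketal equilibrium, with retention at C8, the tertiary C10 hydroxyl being too hindered to compete.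

Step 17
Reactants: 24 (4Z,6R,8S,10S)-13-acetoxy-10-hydroxy-8-(methacryloyloxy)-1-oxogermacra-4,7(11)-dien-12,6-olide
Product: 25 (4Z,6R,8S,10S)-10,13-diacetoxy-8-(methacryloyloxy)-1-oxogermacra-4,7(11)-dien-12,6-olide (target)
Conditions: Ac2O, Sc(OTf)3 (cat.), MeCN, −20 to 0 °C
Reagents that add atoms: acetic anhydride, CC(=O)OC(C)=O
Why: Lewis-acid-catalysed acetylation with acetic anhydride acylates tertiary alcohols at low temperature, and the α-keto carbinol should resist ionisation and elimination, so C10 keeps its configuration.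

**Compound list**

1 | (S)-citramalic acid | C[C@](O)(CC(=O)O)C(=O)O | starting material
2 | 2-[(4S)-2,2,4-trimethyl-5-oxo-1,3-dioxolan-4-yl]acetic acid | C[C@@]1(CC(=O)O)OC(C)(C)OC1=O | intermediate
3 | tert-butyl(diphenyl)(prop-2-yn-1-yloxy)silane | C#CCO[Si](c1ccccc1)(c1ccccc1)C(C)(C)C | starting material
4 | 2-[(4S)-2,2,4-trimethyl-5-oxo-1,3-dioxolan-4-yl]acetyl chloride | C[C@@]1(CC(=O)Cl)OC(C)(C)OC1=O | intermediate
5 | (5S)-5-{5-[(tert-butyldiphenylsilyl)oxy]-2-oxopent-3-yn-1-yl}-2,2,5-trimethyl-1,3-dioxolan-4-one | C[C@@]1(CC(=O)C#CCO[Si](c2ccccc2)(c2ccccc2)C(C)(C)C)OC(C)(C)OC1=O | intermediate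
6 | (5S)-5-{(2S)-5-[(tert-butyldiphenylsilyl)oxy]-2-hydroxypent-3-yn-1-yl}-2,2,5-trimethyl-1,3-dioxolan-4-one | C[C@@]1(C[C@H](O)C#CCO[Si](c2ccccc2)(c2ccccc2)C(C)(C)C)OC(C)(C)OC1=O | intermediate
7 | (3S,5S)-5-{3-[(tert-butyldiphenylsilyl)oxy]prop-1-yn-1-yl}-3-hydroxy-3-methyloxolan-2-one | C[C@]1(O)C[C@@H](C#CCO[Si](c2ccccc2)(c2ccccc2)C(C)(C)C)OC1=O | intermediate
8 | (3S,5S)-5-{3-[(tert-butyldiphenylsilyl)oxy]prop-1-yn-1-yl}-3-methyl-3-[(trimethylsilyl)oxy]oxolan-2-one | C[C@]1(O[Si](C)(C)C)C[C@@H](C#CCO[Si](c2ccccc2)(c2ccccc2)C(C)(C)C)OC1=O | intermediate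
9 | but-2-yn-1-ol | CC#CCO | starting material
10 | (2Z)-3-iodobut-2-en-1-ol | C/C(I)=C/CO | intermediate
11 | tert-butyl{[(2Z)-3-iodobut-2-en-1-yl]oxy}dimethylsilane | C/C(I)=C/CO[Si](C)(C)C(C)(C)C | intermediate
12 | oxirane | C1CO1 | starting material
13 | {(2E)-4-[(tert-butyldimethylsilyl)oxy]but-2-en-2-yl}lithium | [Li]/C(C)=C\CO[Si](C)(C)C(C)(C)C | intermediate
14 | (3Z)-5-[(tert-butyldimethylsilyl)oxy]-3-methylpent-3-en-1-ol | OCC/C(C)=C\CO[Si](C)(C)C(C)(C)C | intermediate
15 | tert-butyl{[(2Z)-5-iodo-3-methylpent-2-en-1-yl]oxy}dimethylsilane | ICC/C(C)=C\CO[Si](C)(C)C(C)(C)C | intermediate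
16 | {(3Z)-5-[(tert-butyldimethylsilyl)oxy]-3-methylpent-3-en-1-yl}lithium | [Li]CC/C(C)=C\CO[Si](C)(C)C(C)(C)C | intermediate
17 | (3S,5S)-2-{(3Z)-5-[(tert-butyldimethylsilyl)oxy]-3-methylpent-3-en-1-yl}-5-{3-[(tert-butyldiphenylsilyl)oxy]prop-1-yn-1-yl}-3-methyl-3-[(trimethylsilyl)oxy]oxolan-2-ol (both C2 epimers) | CC(C)(C)[Si](C)(C)OC/C=C(C)\CCC1(O)O[C@H](C#CCO[Si](c2ccccc2)(c2ccccc2)C(C)(C)C)C[C@]1(C)O[Si](C)(C)C | intermediate
18 | (2Z)-5-[(2S,3S,5S)-5-{3-[(tert-butyldiphenylsilyl)oxy]prop-1-yn-1-yl}-3-hydroxy-2-methoxy-3-methyloxolan-2-yl]-3-methylpent-2-en-1-ol | OC/C=C(C)\CC[C@]1(OC)O[C@H](C#CCO[Si](c2ccccc2)(c2ccccc2)C(C)(C)C)C[C@]1(C)O | intermediate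
19 | (2Z)-5-[(2S,3S,5S)-5-{3-[(tert-butyldiphenylsilyl)oxy]prop-1-yn-1-yl}-3-hydroxy-2-methoxy-3-methyloxolan-2-yl]-3-methylpent-2-enal | O=C/C=C(C)\CC[C@]1(OC)O[C@H](C#CCO[Si](c2ccccc2)(c2ccccc2)C(C)(C)C)C[C@]1(C)O | intermediate
20 | (1S,4Z,6R,8S,10S)-13-[(tert-butyldiphenylsilyl)oxy]-10-hydroxy-1-methoxy-1,8-epoxygermacra-4,7(11)-dien-12,6-olide | CO[C@]12CC/C(C)=C\[C@H]3OC(=O)C(CO[Si](c4ccccc4)(c4ccccc4)C(C)(C)C)=C3[C@H](C[C@]1(C)O)O2 | intermediate
21 | (1S,4Z,6R,8S,10S)-10,13-dihydroxy-1-methoxy-1,8-epoxygermacra-4,7(11)-dien-12,6-olide | CO[C@]12CC/C(C)=C\[C@H]3OC(=O)C(CO)=C3[C@H](C[C@]1(C)O)O2 | intermediate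
22 | (4Z,6R,8S,10S)-8,10,13-trihydroxy-1-oxogermacra-4,7(11)-dien-12,6-olide | O[C@H]1C[C@](C)(O)C(=O)CC/C(C)=C\[C@H]2OC(=O)C(CO)=C12 | intermediate
23 | (4Z,6R,8S,10S)-13-acetoxy-8,10-dihydroxy-1-oxogermacra-4,7(11)-dien-12,6-olide | O[C@H]1C[C@](C)(O)C(=O)CC/C(C)=C\[C@H]2OC(=O)C(COC(C)=O)=C12 | intermediate
24 | (4Z,6R,8S,10S)-13-acetoxy-10-hydroxy-8-(methacryloyloxy)-1-oxogermacra-4,7(11)-dien-12,6-olide | C=C(C)C(=O)O[C@H]1C[C@](C)(O)C(=O)CC/C(C)=C\[C@H]2OC(=O)C(COC(C)=O)=C12 | intermediate
25 | (4Z,6R,8S,10S)-10,13-diacetoxy-8-(methacryloyloxy)-1-oxogermacra-4,7(11)-dien-12,6-olide | C=C(C)C(=O)O[C@H]1C[C@](C)(OC(C)=O)C(=O)CC/C(C)=C\[C@H]2OC(=O)C(COC(C)=O)=C12 | target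

**Step count.** Total: 17 steps. Longest linear sequence: 13 steps (steps 1–5, then 10–17).

**Steps most likely to fail**

Step 13. The macrocyclic oxidative cyclisation may not compete with oligomerisation or decomposition of the alkyne–molybdenum complex at high dilution, and facial selectivity at C6 may be poor. The fallback uses known chemistry, sets out from 19 and comes back at 21. The ring would be closed first by the established zerovalent-nickel-catalysed reductive macrocyclisation of alkynals (Ni(cod)2, IMes·HCl, KOt-Bu, Et3SiH, THF, high dilution). This forms C6–C7 with syn delivery of hydrogen to C11 and should give the macrocyclic allylic triethylsilyl ether F1. n-Bu4NF then removes both silyl groups to give the 6,10,13-triol F2. TEMPO/PhI(OAc)2 oxidises the primary allylic alcohol to the enal F3, whose formyl group is trans to C6 and cannot form a lactol. I2/DMAP/K2CO3 iodinates the α-position to give the iodo enal F4, with iodine cis to the C6 carbinol. Pd(PPh3)4/CO/Et3N closes the butenolide by carbonylative lactonisation (C11–C12) to the formyl butenolide F5, and Luche reduction (NaBH4, CeCl3) of the aldehyde gives 21.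

Step 10. The organolithium may add twice if the hemiketal alkoxide collapses before the quench, or may be consumed by attack at silicon or by propargylic deprotonation. The fallback sets out from 7 and comes back at 18. Aminolysis of the lactone (MeNHOMe·HCl, i-PrMgCl, THF) gives the dihydroxy Weinreb amide F6, and Et3SiOTf/2,6-lutidine gives the bis(triethylsilyl) ether F7. Addition of 16 through the stable chelated tetrahedral intermediate gives the ketone F8. Camphorsulfonic acid in methanol then removes the three labile silyl groups and closes the methyl ketal to 18.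

Step 17. Acylation of the tertiary α-ketol may be slow and accompanied by elimination, acyl shift or polymerisation of the methacrylate. The fallback changes the order of the end game, sets out from 21 (isolated after the fluoride stage of step 14) and comes back at 25. Ac2O/DMAP/Et3N at 40 °C acetylates both hydroxyls while C1 is still a ketal and no methacrylate is present, giving the diacetate F9. Pyridinium p-toluenesulfonate in acetone–water hydrolyses the ketal to the 8-hydroxy ketone F10, and methacryloylation as in step 16 gives 25.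

Further compounds
F1 | step 13 | macrocyclic ketal with 6R triethylsilyloxy group and exocyclic C7=C11H–CH2OSi(t-Bu)Ph2 alkene (C6 trans to C13), from reductive cyclisation of 19 | CO[C@]12CC/C(C)=C\[C@@H](O[Si](CC)(CC)CC)/C(=C/CO[Si](c3ccccc3)(c3ccccc3)C(C)(C)C)[C@H](C[C@]1(C)O)O2
F2 | step 13 | 6,10,13-triol of the same macrocyclic ketal | CO[C@]12CC/C(C)=C\[C@@H](O)/C(=C/CO)[C@H](C[C@]1(C)O)O2
F3 | step 13 | macrocyclic ketal 6,10-diol with C13 aldehyde (enal, formyl trans to C6) | CO[C@]12CC/C(C)=C\[C@@H](O)/C(=C/C=O)[C@H](C[C@]1(C)O)O2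
F4 | step 13 | 11-iodo derivative of the enal (iodine cis to C6) | CO[C@]12CC/C(C)=C\[C@@H](O)/C(=C(I)/C=O)[C@H](C[C@]1(C)O)O2
F5 | step 13 | (1S,4Z,6R,8S,10S)-10-hydroxy-1-methoxy-13-oxo-1,8-epoxygermacra-4,7(11)-dien-12,6-olide | CO[C@]12CC/C(C)=C\[C@H]3OC(=O)C(C=O)=C3[C@H](C[C@]1(C)O)O2
F6 | step 10 | (2S,4S)-7-[(tert-butyldiphenylsilyl)oxy]-2,4-dihydroxy-N-methoxy-N,2-dimethylhept-5-ynamide | CON(C)C(=O)[C@@](C)(O)C[C@H](O)C#CCO[Si](c1ccccc1)(c1ccccc1)C(C)(C)C
F7 | step 10 | (2S,4S)-7-[(tert-butyldiphenylsilyl)oxy]-N-methoxy-N,2-dimethyl-2,4-bis[(triethylsilyl)oxy]hept-5-ynamide | CON(C)C(=O)[C@@](C)(O[Si](CC)(CC)CC)C[C@H](O[Si](CC)(CC)CC)C#CCO[Si](c1ccccc1)(c1ccccc1)C(C)(C)C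
F8 | step 10 | open-chain C1 ketone: (2Z,7S,9S)-1-[(tert-butyldimethylsilyl)oxy]-12-[(tert-butyldiphenylsilyl)oxy]-3,7-dimethyl-7,9-bis[(triethylsilyl)oxy]dodec-2-en-10-yn-6-one | CC(C)(C)[Si](C)(C)OC/C=C(C)\CCC(=O)[C@@](C)(O[Si](CC)(CC)CC)C[C@H](O[Si](CC)(CC)CC)C#CCO[Si](c1ccccc1)(c1ccccc1)C(C)(C)C
F9 | step 17 | (1S,4Z,6R,8S,10S)-10,13-diacetoxy-1-methoxy-1,8-epoxygermacra-4,7(11)-dien-12,6-olide | CO[C@]12CC/C(C)=C\[C@H]3OC(=O)C(COC(C)=O)=C3[C@H](C[C@]1(C)OC(C)=O)O2
F10 | step 17 | (4Z,6R,8S,10S)-10,13-diacetoxy-8-hydroxy-1-oxogermacra-4,7(11)-dien-12,6-olide | O[C@H]1C[C@](C)(OC(C)=O)C(=O)CC/C(C)=C\[C@H]2OC(=O)C(COC(C)=O)=C12
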